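Assumption: the target SMILES contains no stereocentres (mollicellin B is achiral), so no enantiocontrol is needed and the route delivers the single compound drawn.

## Retrosynthetic overview

1. Open the depsidone lactone (aryl ester C–O) last, giving a diaryl-ether hydroxy acid.
2. Cut the diaryl ether C–O bond (SNAr) into an A-ring 2-chloro-3-formylbenzoate and a B-ring 7-hydroxychroman-4-one of similar size.
3. A ring: 3-chlorotoluene, then meta C–H borylation/oxidation, para-iodination, directed ortho-metalation/formylation and carbonylation.
4. B ring: catechol, then veratrole ortho-methylation, meta C–H borylation/oxidation, and pyranone annulation with 3-methylbut-2-enoic acid, followed by selective 7-O-demethylation.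
5. Ring order: the pyranone ring of the chromanone is built first (B branch); the central seven-membered dioxepinone is closed last (ether bond, then lactone).

## Route

### A-ring fragment

**Step 1**
Reactants: 1, 3-chlorotoluene
Product: 2, 3-chloro-5-methylphenol
Conditions: [Ir(OMe)(cod)]2 (1 mol %), dtbpy, HBpin, hexane, 60 °C; then Oxone, acetone–H2O, rt (one pot)
Reagents that add atoms: Oxone, potassium peroxymonosulfate, [K+].[O-]S(=O)(=O)OO (oxygen source; the Bpin group is transient)
Why: Sterically controlled Ir-catalysed C–H borylation occurs only at C5, the one position not ortho to a substituent, and the aryl boronate is oxidised to the phenol.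

**Step 2**
Reactants: 2, 3-chloro-5-methylphenol
Product: 3, 1-chloro-3-methoxy-5-methylbenzene
Conditions: MeI, K2CO3, acetone, reflux
Reagents that add atoms: iodomethane, CI
Why: Williamson O-methylation; the methyl ether later serves as ortho-director and as the phenol protecting group.

**Step 3**
Reactants: 3, 1-chloro-3-methoxy-5-methylbenzene
Product: 4, 1-chloro-2-iodo-5-methoxy-3-methylbenzene (iodine para to OMe, between Cl and CH3)
Conditions: NIS (1.05 equiv), TFA (cat.), MeCN, 0 °C → rt
Reagents that add atoms: N-iodosuccinimide, O=C1CCC(=O)N1I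
Why: Electrophilic aromatic iodination goes para to the methoxy group, the strongest director, as is usual for 3,5-disubstituted anisoles.

**Step 4**
Reactants: 4, 1-chloro-2-iodo-5-methoxy-3-methylbenzene
Product: 5, 2-chloro-3-iodo-6-methoxy-4-methylbenzaldehyde
Conditions: LiTMP (1.2 equiv), THF, −78 °C, 1 h; DMF, −78 → 0 °C; aq. NH4Cl
Reagents that add atoms: N,N-dimethylformamide, CN(C)C=O
Why: Directed ortho-metalation removes the most acidic ring proton (flanked by OMe and Cl) with an amide base that does not undergo I/Li exchange, and DMF formylates the aryllithium.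

**Step 5**
Reactants: 5, 2-chloro-3-iodo-6-methoxy-4-methylbenzaldehyde
Product: 6, benzyl 2-chloro-3-formyl-4-methoxy-6-methylbenzoate
Conditions: Pd(OAc)2 (5 mol %), Xantphos (6 mol %), CO (1–5 bar), BnOH (3 equiv), Et3N, toluene, 80 °C
Reagents that add atoms: carbon monoxide, [C-]#[O+]; benzyl alcohol, OCc1ccccc1
Why: Pd-catalysed alkoxycarbonylation; oxidative addition is selective for C–I over C–Cl, and the aldehyde is tolerated.

### B-ring fragment

**Step 6**
Reactants: 7, catechol
Product: 8, 1,2-dimethoxybenzene (veratrole)
Conditions: MeI (2.5 equiv), K2CO3, acetone, reflux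
Reagents that add atoms: iodomethane, CI
Why: Double Williamson O-methylation.

**Step 7**
Reactants: 8, veratrole
Product: 9, 1,2-dimethoxy-3-methylbenzene
Conditions: n-BuLi, TMEDA, Et2O, 0 °C → rt; MeI, 0 °C
Reagents that add atoms: iodomethane, CI
Why: Directed ortho-lithiation next to OMe and C-methylation of the aryllithium.

**Step 8**
Reactants: 9, 1,2-dimethoxy-3-methylbenzene
Product: 10, 3,4-dimethoxy-5-methylphenol
Conditions: [Ir(OMe)(cod)]2 (1.5 mol %), dtbpy, B2pin2, THF, 80 °C; then 30 % H2O2, aq. NaOH, 0 °C
Reagents that add atoms: hydrogen peroxide, OO (oxygen source)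
Why: Ir-catalysed borylation of a 1,2,3-trisubstituted arene occurs only at C5 (no ortho substituent), and the boronate is oxidised to the phenol.

**Step 9**
Reactants: 10, 3,4-dimethoxy-5-methylphenol; 11, 3-methylbut-2-enoic acid
Product: 12, 6,7-dimethoxy-2,2,5-trimethylchroman-4-one
Conditions: Eaton's reagent (P2O5/MeSO3H), 70 °C, 2 h
Reagents that add atoms: none
Why: Friedel–Crafts acylation ortho to the free OH at the carbon para to the 3-OMe and next to CH3 (the same site preference as orcinol and 3,4-dimethoxyphenol), then intramolecular oxa-Michael addition closes the 2,2-dimethylpyranone.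

**Step 10**
Reactants: 12, 6,7-dimethoxy-2,2,5-trimethylchroman-4-one
Product: 13, 7-hydroxy-6-methoxy-2,2,5-trimethylchroman-4-one
Conditions: EtSNa (EtSH, NaH), DMF, 100 °C; aq. HCl work-up
Reagents that add atoms: none
Why: Thiolate SN2 demethylation is selective for the methoxy para to the ketone, whose phenoxide is a vinylogous carboxylate; the 6-OMe, meta to C=O, is retained.

### Fragment union and endgame

**Step 11**
Reactants: 6, benzyl 2-chloro-3-formyl-4-methoxy-6-methylbenzoate; 13, 7-hydroxy-6-methoxy-2,2,5-trimethylchroman-4-one
Product: 14, benzyl 3-formyl-4-methoxy-2-[(6-methoxy-2,2,5-trimethyl-4-oxochroman-7-yl)oxy]-6-methylbenzoate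
Conditions: Cs2CO3, DMSO, 100 °C, N2
Reagents that add atoms: none
Why: SNAr diaryl-ether formation; the chloride is activated by the ortho formyl group (resonance) and the ortho ester (induction), and the only free OH of 13 is the 7-phenol.

**Step 12**
Reactants: 14, the diaryl ether benzyl ester
Product: 15, 3-formyl-4-hydroxy-2-[(6-hydroxy-2,2,5-trimethyl-4-oxochroman-7-yl)oxy]-6-methylbenzoic acid
Conditions: BBr3 (8 equiv), CH2Cl2, −78 °C → rt; H2O
Reagents that add atoms: none
Why: Lewis-acid cleavage removes both aryl methyl ethers and the benzyl ester in one operation; the diaryl ether, aldehyde, ketone and the vinylogous-ester pyranone oxygen survive.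

**Step 13**
Reactants: 15, the hydroxy acid
Product: 16, mollicellin B
Conditions: TFAA, toluene (5 mM), 0 °C → rt; aq. NaHCO3
Reagents that add atoms: none
Why: Mixed-anhydride lactonisation (classical depsidone ring closure) by the B-ring 6-OH, the only phenol placed for a seven-membered ring; the A-ring OH is chelated to the ortho CHO, and any transient trifluoroacetate is hydrolysed on work-up.

## Compound list

1 | 3-chlorotoluene | Cc1cccc(Cl)c1 | starting material
2 | 3-chloro-5-methylphenol | Cc1cc(O)cc(Cl)c1 | intermediate
3 | 1-chloro-3-methoxy-5-methylbenzene | COc1cc(C)cc(Cl)c1 | intermediate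
4 | 1-chloro-2-iodo-5-methoxy-3-methylbenzene | COc1cc(C)c(I)c(Cl)c1 | intermediate
5 | 2-chloro-3-iodo-6-methoxy-4-methylbenzaldehyde | COc1cc(C)c(I)c(Cl)c1C=O | intermediate
6 | benzyl 2-chloro-3-formyl-4-methoxy-6-methylbenzoate | COc1cc(C)c(C(=O)OCc2ccccc2)c(Cl)c1C=O | intermediate
7 | catechol | Oc1ccccc1O | starting material
8 | 1,2-dimethoxybenzene | COc1ccccc1OC | intermediate
9 | 1,2-dimethoxy-3-methylbenzene | COc1cccc(C)c1OC | intermediate
10 | 3,4-dimethoxy-5-methylphenol | COc1cc(O)cc(C)c1OC | intermediate
11 | 3-methylbut-2-enoic acid | CC(C)=CC(=O)O | starting material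
12 | 6,7-dimethoxy-2,2,5-trimethylchroman-4-one | COc1cc2OC(C)(C)CC(=O)c2c(C)c1OC | intermediate
13 | 7-hydroxy-6-methoxy-2,2,5-trimethylchroman-4-one | COc1c(O)cc2OC(C)(C)CC(=O)c2c1C | intermediate
14 | benzyl 3-formyl-4-methoxy-2-[(6-methoxy-2,2,5-trimethyl-4-oxochroman-7-yl)oxy]-6-methylbenzoate | Cc1cc(OC)c(C=O)c(Oc2cc3OC(C)(C)CC(=O)c3c(C)c2OC)c1C(=O)OCc1ccccc1 | intermediate
15 | 3-formyl-4-hydroxy-2-[(6-hydroxy-2,2,5-trimethyl-4-oxochroman-7-yl)oxy]-6-methylbenzoic acid | Cc1cc(O)c(C=O)c(Oc2cc3OC(C)(C)CC(=O)c3c(C)c2O)c1C(=O)O | intermediate
16 | mollicellin B (achiral) | Cc1cc(O)c(C=O)c2c1C(=O)Oc1c(cc3c(c1C)C(=O)CC(C)(C)O3)O2 | target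

## Summary

Total steps: 13.
Longest linear sequence: 8 (steps 1–5 or 6–10, then 11–13).

Steps most likely to fail:

- **Step 11 (SNAr union).** The chloride is flanked by two ortho groups, the phenoxide is weakly nucleophilic, and base-mediated aldol condensation of the chromanone CH2 with the aldehyde is possible. Fallback: reverse the order of the two ring bonds. Acylate the 6-OH of a 7-O-MOM-protected 6,7-dihydroxychromanone with the A-ring acid chloride (ester first), remove the MOM group, and close the seven-membered ring by intramolecular SNAr, which needs far less activation.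
- **Step 10 (selective 7-O-demethylation).** The 6-OMe may be cleaved as well, or instead. Fallback: differentiate the two oxygens from the start. Convert o-cresol to 2-methoxy-3-methylphenol (methylation, ortho-lithiation/borate oxidation), then O-silylate and apply Ir borylation/oxidation to reach 4-methoxy-5-methylresorcinol. Annulation with 11 then gives 13 directly with the 7-OH already free.
- **Step 9 (regiochemistry of acylation).** Acylation could occur at the position between OH and OMe, giving the 5,6-dimethoxy-2,2,7-trimethyl isomer. Fallback: replace Friedel–Crafts control with a halogen-defined site. Protect 10 as its MOM ether, brominate with NBS para to the 3-OMe, carry out Br/Li exchange and acylate with N-methoxy-N,3-dimethylbut-2-enamide; acid then removes the MOM group and triggers the oxa-Michael closure to 12.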